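Partner is a conserved count: however a flask is run, the partner sitting on substrate's descendants can't exceed what was charged, just as a tank can't hold more tracer than was injected. The turnover budget is 0.800 in the set-ups asked about: the partner charged per substrate charged. The tetra adduct, by its name, carries 4 partners, so its ceiling is the budget divided by 4, here 20.0% of the substrate charged.

| setting | red | violet | amber | grey | theta | eta | epsilon | gamma |
|---|---|---|---|---|---|---|---|---|
| substrate | 0.20 M | 0.10 M | 0.40 M | 0.20 M | 0.20 M | 0.20 M | 0.20 M | 0.20 M |
| partner | 0.16 M | 0.16 M | 0.16 M | 0.16 M | 0.160 M | 0.160 M (fed, over 4.00 h) | 0.160 M | 0.160 M |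
| capture agent | 0.060 M | 0.060 M | 0.060 M | 0.090 M | 0.0600 M | 0.0600 M | 0.0600 M | 0.0600 M |
| remark | run made earlier | run made earlier | run made earlier | run made earlier | a single well-mixed tank run continuously and read at steady state, 8.0 h in it on average | all but partner at the start; partner goes in evenly over 4.00 h, the run ends at 8.0 h | one stirred flow tank at steady state, fed with the mixture as stated, mean residence time 24.0 h | everything together in a closed stirred flask, run for 8.0 h |
| time |  |  |  |  |  | 8.0 h |  | 8.0 h |

- red (time / h: tetra adduct / %, trapped intermediate / %): 0.250: 6, 1; 0.667: 0, 1; 1.33: 2, 5; 2.00: 1, 6; 3.00: 0, 10; 4.00: 0, 13; 5.00: 5, 17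
- violet (time / h: tetra adduct / %, trapped intermediate / %): 1.33: 5, 5; 3.00: 11, 10; 4.00: 9, 18; 6.00: 19, 17; 8.00: 18, 24; 10.0: 12, 29
- amber (time / h: tetra adduct / %, trapped intermediate / %): 0.833: 0, 2; 1.33: 1, 0; 2.00: 0, 3; 2.50: 0, 7; 4.00: 0, 6; 6.00: 0, 11; 10.0: 0, 10
- grey (time / h: tetra adduct / %, trapped intermediate / %): 2.00: 0, 8; 4.00: 1, 17; 6.00: 1, 23; 8.00: 3, 26; 10.0: 4, 29

(each reading ± 2 percentage points)

- the stated concentrations are those of everything mixed, before any reaction; amounts are the same in each set-up
- the feed brings no volume worth counting
- the earlier runs were made in a closed, stirred flask

1. the set-up with the highest share of tetra adduct in all that became tetra adduct or trapped intermediate, at the outlet or at the end ("none" if the first two lie within 2 percentage points) (theta / eta / epsilon / gamma / none)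
2. share of tetra adduct in all that became tetra adduct or trapped intermediate, at the outlet or at the end, theta
3. share of tetra adduct in all that became tetra adduct or trapped intermediate, at the outlet or at the end, eta
4. share of tetra adduct in all that became tetra adduct or trapped intermediate, at the outlet or at the end, epsilon
5. share of tetra adduct in all that became tetra adduct or trapped intermediate, at the outlet or at the end, gamma

The earlier runs seem to follow the budget. Violet has a budget of 1.60 and its last tetra adduct reading is 12%, while amber has 0.400 and reads 0%, each with a scatter of 2 percentage points.

Two chemists argue at the board. The counter says the charges are equal in theta, eta, epsilon and gamma, so the budget is equal, and the vessel should matter little. Red has that budget, its last 3 tetra adduct readings average 1.67%, and its last trapped intermediate reading is 17%. That makes a share of about 8.93% in each set-up, and the counter's answer is "none".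

The forecaster disagrees and gives each vessel its own number, though of the two flow tanks the forecast says: “Theta versus epsilon is a close, uncertain call”. The forecast gives 20% for theta, 7% for eta, 19% for epsilon and 13% for gamma, and names theta as best.

The simulation gives 28.3% for theta, 10.8% for eta, 22.6% for epsilon and 9.58% for gamma, so the best is theta. Theta and epsilon lie 5.7 points apart against a margin of 2 points, so the answer is theta and not the counter's "none". The forecast named the same set-up, though its theta stands 8.3 points low.

    substrate + partner → first product (k = 0.140 /M/min)
    partner + first product → double product (k = 0.0880 /M/min)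
    partner + double product → triple product (k = 0.260 /M/min)
    partner + triple product → tetra adduct (k = 0.260 /M/min)
    2 substrate → homo dimer (k = 3.40 × 10⁻⁴ /M/min)
    first product + capture agent → trapped intermediate (k = 0.0360 /M/min)

The count still balances in gamma at 8.00 h. With none on substrate or homo dimer, one partner on first product and on trapped intermediate, two on double product, 3 on triple product and 4 on tetra adduct, the sum is 0.800 against the budget of 0.800, and partner, the limiting reagent, stands at 0% of its charge. The counter's ground is closed flasks with different budgets. The neighbour like gamma but with 0.080 M of substrate has a budget of 2.00 and a ceiling of 50.0%. At 8.00 h its count, with the partner still free, sums to 2.00, its tetra adduct stands at 24.9%, and its share is 50.3%.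

All runs stem from a simulated flask with constants of no real substance; the scatter is artificial.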